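Target: epigallocatechin-(4β→8)-epigallocatechin 3-O-gallate-(4β→8)-epigallocatechin. Removing 18 benzyl ethers and cutting both C4–C8 interflavan bonds (flavan-4-yl cation + ring-A arene, built bottom-up) leads to one monomer, penta-O-benzyl-(−)-epigallocatechin: unchanged it is the lower unit, C4-oxidised and galloylated the middle unit, C4-oxidised the upper unit.
The monomer comes from a racemic flavan-3-one. C2 and C3 are set together by hydrogenation with dynamic kinetic resolution, and each C4 is set in its coupling by the 2,3-cis ring.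
The pyran ring C (O1–C2–C3–C4–C4a–C8a) of all three units comes from the furan ring (O1–C2–C3–C3a–C7a) of a flat, achiral 2-benzylbenzofuran. One O-atom transfer starts the sequence epoxide → acyl o-quinone methide → dienol → oxa-6π closure; this moves O1 onto the benzylic carbon (new C2), makes the old furan C2 into C3=O and the old furan C3 into C4H2.
Enabling feature: the enol-ether C2=C3 bond of the furan ring lies between O1 and the 4,6-dioxygenated ring A, which open the epoxide to the quinone methide, and an exocyclic ArCH2. That CH2 is the only enolisable site of the resulting ketone and the sixth atom of the oxatriene that starts at the quinone-methide oxygen.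
Ring order: rings A and B and the furan ring are bought and joined by aurone condensation, then furan → pyran by ring expansion. No further ring is formed.

Key step: step 5

Assumption: compounds 1, 3 and 14 are taken as catalogue chemicals, and dimethyldioxirane as a freshly prepared, titrated acetone solution.

Step 1
Reactants: 1 4,6-dihydroxybenzofuran-3(2H)-one
Product: 2 4,6-bis(benzyloxy)benzofuran-3(2H)-one
Conditions: BnBr (2.2 equiv), K2CO3, DMF, 25–50 °C
Reagents that add atoms: benzyl bromide, BrCc1ccccc1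
Why: Williamson ether synthesis on the two phenols with a weak base that leaves the less acidic C2 methylene of the coumaranone untouched; no stereocentre is formed.

Step 2
Reactants: 2 4,6-bis(benzyloxy)benzofuran-3(2H)-one; 3 3,4,5-tris(benzyloxy)benzaldehyde
Product: 4 (Z)-4,6-bis(benzyloxy)-2-[3,4,5-tris(benzyloxy)benzylidene]benzofuran-3(2H)-one (penta-O-benzyl aurone)
Conditions: neutral Al2O3, CH2Cl2, 25 °C
Reagents that add atoms: none
Why: Aldol condensation (aurone synthesis) of the activated C2 methylene with the aldehyde, which should give the thermodynamically preferred Z alkene because the E isomer suffers an aryl/carbonyl clash.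

Step 3
Reactants: 4 penta-O-benzyl aurone
Product: 5 (Z)-4,6-bis(benzyloxy)-2-[3,4,5-tris(benzyloxy)benzylidene]-2,3-dihydrobenzofuran-3-ol (racemic at C3)
Conditions: NaBH4, CeCl3·7H2O, MeOH–THF, −20 °C
Reagents that add atoms: none
Why: Luche reduction delivers hydride 1,2 to the enone carbonyl, and the racemic carbinol centre is erased in the next step.

Step 4
Reactants: 5 the allylic alcohol
Product: 6 4,6-bis(benzyloxy)-2-[3,4,5-tris(benzyloxy)benzyl]benzofuran
Conditions: Et3SiH (3 equiv), CF3CO2H, CH2Cl2, −40 → 0 °C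
Reagents that add atoms: none
Why: Ionic hydrogenation: acid ionises the allylic alcohol to the delocalised (benzofuran-2-yl)(aryl)methyl cation, and hydride capture at either terminus converges on the aromatic benzofuran under the acidic conditions.

Step 5
Reactants: 6 4,6-bis(benzyloxy)-2-[3,4,5-tris(benzyloxy)benzyl]benzofuran
Product: 11 rac-5,7-bis(benzyloxy)-2-[3,4,5-tris(benzyloxy)phenyl]chroman-3-one (racemic penta-O-benzyl flavan-3-one), via benzofuran epoxide 7 (not isolated), via acyl o-quinone methide 8 (not isolated), via dienol o-quinone methide 9 (not isolated), via 2H-chromen-3-ol 10 (not isolated)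
Conditions: DMDO (1.0 equiv, acetone), 4 Å MS, CH2Cl2, −78 → −30 °C; volatiles off at −30 °C; i-Pr2NEt (10 mol %), CH2Cl2 (2 mM), −30 → 25 °C
Reagents that add atoms: dimethyldioxirane, CC1(C)OO1
Why: Proposed new method: DMDO transfers one oxygen to the furan C2=C3 bond of 6 to give epoxide 7, whose benzylic C3–O(epoxide) bond and ring C2–O1 bond open to the Z acyl o-quinone methide 8; the hindered amine enolises the ArCH2 group to dienol 9, which closes to 2H-chromen-3-ol 10 and ketonises to 11, so that the benzylic carbon ends up between O1 and the old furan C2 (five- to six-membered ring). The closest known reaction types are the dimethyldioxirane epoxidation of benzofurans with valence isomerisation of the epoxides to o-quinone methides, and the oxa-6π electrocyclisation of vinyl o-quinone methides to 2H-chromenes; joining them into a ring expansion is new. The pyran ring closes by a thermal disrotatory oxa-6π electrocyclisation that forms the O1–C2 bond, is driven by rearomatisation of ring A, and uses the Z geometry inherited from the furan ring. The only new stereocentre, C2, is formed racemic and is deliberately left uncontrolled, because it is α to the ketone and is set in step 6. The step needs O-transfer to the furan double bond only (secured by its enol-ether character reinforced by the 4- and 6-benzyloxy donors, by low temperature and by one equivalent of a neutral oxidant that spares arenes and benzyl ethers), opening to 8 rather than a 1,2-hydride shift to a coumaranone (secured by the same donors, which stabilise charge at the benzylic carbon), and regiospecific enolisation (the other α position of 8 is vinylic). Removing residual oxidant before the base is added protects enol 10, and high dilution with sieves disfavours dimerisation or hydration of 8.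

Step 6
Reactants: 11 racemic penta-O-benzyl flavan-3-one
Product: 12 (2R,3R)-5,7-bis(benzyloxy)-2-[3,4,5-tris(benzyloxy)phenyl]chroman-3-ol (penta-O-benzyl-(−)-epigallocatechin)
Conditions: RuCl2[(Ra)-Xyl-SDP][(S,S)-DPEN] (0.5 mol %), KOt-Bu (20 mol %), H2 (50 atm), i-PrOH–toluene, 25 °C
Reagents that add atoms: none
Why: Noyori-type bifunctional ketone hydrogenation under dynamic kinetic resolution, as known for α-aryl cycloalkanones: alkoxide-mediated enolisation should interconvert the C2 epimers faster than reduction, and the catalyst antipode matched to the (2R)-ketone delivers hydride to C3 anti to the C2 aryl group, giving the 2,3-cis (2R,3R)-alcohol.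

Step 7
Reactants: 12 penta-O-benzyl-(−)-epigallocatechin
Product: 13 (2R,3R,4S)-5,7-bis(benzyloxy)-4-(2-ethoxyethoxy)-2-[3,4,5-tris(benzyloxy)phenyl]chroman-3-ol (4β-(2-ethoxyethoxy) derivative of 12)
Conditions: DDQ (2 equiv), 2-ethoxyethanol (5 equiv), CH2Cl2, 25 °C
Reagents that add atoms: 2-ethoxyethanol, CCOCCO
Why: DDQ benzylic C–H oxidation by hydride abstraction at C4, the only position whose cation is stabilised by O1 and the 5- and 7-benzyloxy groups, followed by capture of the alcohol on the β face, trans to the axial 3-OH.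

Step 8
Reactants: 13 4β-(2-ethoxyethoxy) derivative; 14 3,4,5-tris(benzyloxy)benzoic acid
Product: 15 (2R,3R,4S)-5,7-bis(benzyloxy)-4-(2-ethoxyethoxy)-2-[3,4,5-tris(benzyloxy)phenyl]chroman-3-yl 3,4,5-tris(benzyloxy)benzoate
Conditions: DCC, DMAP, CH2Cl2, 25 °C
Reagents that add atoms: none
Why: Steglich esterification acylates the single free (axial) hydroxyl under neutral conditions that leave the acid-labile C4 ether and all stereocentres untouched.

Step 9
Reactants: 15 galloylated C4 electrophile; 12 penta-O-benzyl-(−)-epigallocatechin (4 equiv)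
Product: 16 [penta-O-benzyl-epigallocatechin 3-O-(tri-O-benzyl)gallate]-(4β→8)-[penta-O-benzyl-epigallocatechin]
Conditions: TMSOTf (0.5 equiv), CH2Cl2, −78 °C
Reagents that add atoms: none
Why: Lewis-acid ionisation of the C4 ether gives the flavan-4-yl cation (Friedel–Crafts-type interflavan coupling); the α-face 3-O-galloyl group and the 2,3-cis ring direct C8 of 12, its most nucleophilic ring-A position, to the β face (3,4-trans), and the excess of 12 suppresses chain growth.

Step 10
Reactants: 13 4β-(2-ethoxyethoxy) derivative (slow addition); 16 protected dimer (2 equiv)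
Product: 17 [penta-O-benzyl-epigallocatechin]-(4β→8)-[penta-O-benzyl-epigallocatechin 3-O-(tri-O-benzyl)gallate]-(4β→8)-[penta-O-benzyl-epigallocatechin]
Conditions: TMSOTf (0.5 equiv), CH2Cl2, −78 → −40 °C
Reagents that add atoms: none
Why: The same Friedel–Crafts-type flavan-4-yl cation coupling: the only free C8 of 16 is that of its upper unit, and attack trans to the axial 3-oxygen of the 2,3-cis cation should set the new C4 as 4β.

Step 11
Reactants: 17 protected trimer
Product: 18 epigallocatechin-(4β→8)-epigallocatechin 3-O-gallate-(4β→8)-epigallocatechin (target)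
Conditions: H2 (1 atm), 20% Pd(OH)2/C, THF–MeOH–H2O, 25 °C
Reagents that add atoms: none
Why: Catalytic hydrogenolysis cleaves all eighteen aryl benzyl ethers under neutral conditions that leave the gallate ester, the interflavan bonds and every stereocentre intact.

Compound list
1 | 4,6-dihydroxybenzofuran-3(2H)-one | O=C1COc2cc(O)cc(O)c12 | starting material
2 | 4,6-bis(benzyloxy)benzofuran-3(2H)-one | O=C1COc2cc(OCc9ccccc9)cc(OCc9ccccc9)c12 | intermediate
3 | 3,4,5-tris(benzyloxy)benzaldehyde | O=Cc1cc(OCc9ccccc9)c(OCc9ccccc9)c(OCc9ccccc9)c1 | starting material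
4 | (Z)-4,6-bis(benzyloxy)-2-[3,4,5-tris(benzyloxy)benzylidene]benzofuran-3(2H)-one | O=C1c2c(OCc9ccccc9)cc(OCc9ccccc9)cc2O/C1=C\c1cc(OCc9ccccc9)c(OCc9ccccc9)c(OCc9ccccc9)c1 | intermediate
5 | (Z)-4,6-bis(benzyloxy)-2-[3,4,5-tris(benzyloxy)benzylidene]-2,3-dihydrobenzofuran-3-ol, racemic at C3 | OC1c2c(OCc9ccccc9)cc(OCc9ccccc9)cc2O/C1=C\c1cc(OCc9ccccc9)c(OCc9ccccc9)c(OCc9ccccc9)c1 | intermediate
6 | 4,6-bis(benzyloxy)-2-[3,4,5-tris(benzyloxy)benzyl]benzofuran | C(c1cc2c(OCc9ccccc9)cc(OCc9ccccc9)cc2o1)c1cc(OCc9ccccc9)c(OCc9ccccc9)c(OCc9ccccc9)c1 | intermediate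
7 | 2,3-epoxide of 6 (cis-fused oxirane on furan C2–C3, racemic) | C(c1cc(OCc9ccccc9)c(OCc9ccccc9)c(OCc9ccccc9)c1)C12OC1c1c(OCc9ccccc9)cc(OCc9ccccc9)cc1O2 | intermediate
8 | (6Z)-3,5-bis(benzyloxy)-6-{2-oxo-3-[3,4,5-tris(benzyloxy)phenyl]propylidene}cyclohexa-2,4-dien-1-one | O=C(Cc1cc(OCc9ccccc9)c(OCc9ccccc9)c(OCc9ccccc9)c1)/C=C1\C(=O)C=C(OCc9ccccc9)C=C1OCc9ccccc9 | intermediate
9 | (6Z)-3,5-bis(benzyloxy)-6-{(2Z)-2-hydroxy-3-[3,4,5-tris(benzyloxy)phenyl]prop-2-enylidene}cyclohexa-2,4-dien-1-one | O/C(=C\c1cc(OCc9ccccc9)c(OCc9ccccc9)c(OCc9ccccc9)c1)/C=C1\C(=O)C=C(OCc9ccccc9)C=C1OCc9ccccc9 | intermediate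
10 | 5,7-bis(benzyloxy)-2-[3,4,5-tris(benzyloxy)phenyl]-2H-chromen-3-ol, racemic | OC1=Cc2c(OCc9ccccc9)cc(OCc9ccccc9)cc2OC1c1cc(OCc9ccccc9)c(OCc9ccccc9)c(OCc9ccccc9)c1 | intermediate
11 | rac-5,7-bis(benzyloxy)-2-[3,4,5-tris(benzyloxy)phenyl]chroman-3-one | O=C1Cc2c(OCc9ccccc9)cc(OCc9ccccc9)cc2OC1c1cc(OCc9ccccc9)c(OCc9ccccc9)c(OCc9ccccc9)c1 | intermediate
12 | (2R,3R)-5,7-bis(benzyloxy)-2-[3,4,5-tris(benzyloxy)phenyl]chroman-3-ol | O[C@@H]1Cc2c(OCc9ccccc9)cc(OCc9ccccc9)cc2O[C@@H]1c1cc(OCc9ccccc9)c(OCc9ccccc9)c(OCc9ccccc9)c1 | intermediate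
13 | (2R,3R,4S)-5,7-bis(benzyloxy)-4-(2-ethoxyethoxy)-2-[3,4,5-tris(benzyloxy)phenyl]chroman-3-ol | O[C@@H]1[C@@H](OCCOCC)c2c(OCc9ccccc9)cc(OCc9ccccc9)cc2O[C@@H]1c1cc(OCc9ccccc9)c(OCc9ccccc9)c(OCc9ccccc9)c1 | intermediate
14 | 3,4,5-tris(benzyloxy)benzoic acid | OC(=O)c1cc(OCc9ccccc9)c(OCc9ccccc9)c(OCc9ccccc9)c1 | starting material
15 | (2R,3R,4S)-5,7-bis(benzyloxy)-4-(2-ethoxyethoxy)-2-[3,4,5-tris(benzyloxy)phenyl]chroman-3-yl 3,4,5-tris(benzyloxy)benzoate | O=C(O[C@@H]1[C@@H](OCCOCC)c2c(OCc9ccccc9)cc(OCc9ccccc9)cc2O[C@@H]1c1cc(OCc9ccccc9)c(OCc9ccccc9)c(OCc9ccccc9)c1)c1cc(OCc9ccccc9)c(OCc9ccccc9)c(OCc9ccccc9)c1 | intermediate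
16 | tridecabenzyl dimer, epigallocatechin 3-O-gallate-(4β→8)-epigallocatechin, all phenols as benzyl ethers, lower 3-OH free | O=C(O[C@@H]1[C@@H](c2c(OCc9ccccc9)cc(OCc9ccccc9)c3c2O[C@H](c2cc(OCc9ccccc9)c(OCc9ccccc9)c(OCc9ccccc9)c2)[C@H](O)C3)c2c(OCc9ccccc9)cc(OCc9ccccc9)cc2O[C@@H]1c1cc(OCc9ccccc9)c(OCc9ccccc9)c(OCc9ccccc9)c1)c1cc(OCc9ccccc9)c(OCc9ccccc9)c(OCc9ccccc9)c1 | intermediate
17 | octadecabenzyl trimer, epigallocatechin-(4β→8)-epigallocatechin 3-O-gallate-(4β→8)-epigallocatechin, all phenols as benzyl ethers, upper and lower 3-OH free | O=C(O[C@@H]1[C@@H](c2c(OCc9ccccc9)cc(OCc9ccccc9)c3c2O[C@H](c2cc(OCc9ccccc9)c(OCc9ccccc9)c(OCc9ccccc9)c2)[C@H](O)C3)c2c(OCc9ccccc9)cc(OCc9ccccc9)c([C@H]3c4c(OCc9ccccc9)cc(OCc9ccccc9)cc4O[C@H](c4cc(OCc9ccccc9)c(OCc9ccccc9)c(OCc9ccccc9)c4)[C@@H]3O)c2O[C@@H]1c1cc(OCc9ccccc9)c(OCc9ccccc9)c(OCc9ccccc9)c1)c1cc(OCc9ccccc9)c(OCc9ccccc9)c(OCc9ccccc9)c1 | intermediate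
18 | epigallocatechin-(4β→8)-epigallocatechin 3-O-gallate-(4β→8)-epigallocatechin (CNP0278699.1) | O=C(O[C@@H]1[C@@H](c2c(O)cc(O)c3c2O[C@H](c2cc(O)c(O)c(O)c2)[C@H](O)C3)c2c(O)cc(O)c([C@H]3c4c(O)cc(O)cc4O[C@H](c4cc(O)c(O)c(O)c4)[C@@H]3O)c2O[C@@H]1c1cc(O)c(O)c(O)c1)c1cc(O)c(O)c(O)c1 | target

Total step count: 11. Longest linear sequence: 11 steps (1 → 2 → 4 → 5 → 6 → 11 → 12 → 13 → 15 → 16 → 17 → 18); compounds 12 and 13 are drawn from this line a second time in steps 9 and 10.

Steps most likely to fail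

1. Step 5 (Proposed new method). The epoxide may rearrange by a 1,2-hydride shift. The quinone methide may also add adventitious water or dimerise before it enolises, or the enol may be oxidised further. The fallback sets out from 4 and comes back at 11, and it keeps a furan-to-pyran enlargement by classical chemistry. Nucleophilic epoxidation of 4 (H2O2, NaOH, MeOH–THF, 0 °C) would give the spiro compound aurone epoxide F1. Treatment with ethanolic KOH enlarges the coumaranone ring, as in the ring-expansion stage of the Auwers synthesis, to the flavonol penta-O-benzylmyricetin F2. LiAlH4 (THF, 0 °C) followed by HCl–MeOH dehydrates the reduced flavonol to penta-O-benzyldelphinidin chloride F3. NaBH4 (MeCN–THF, −20 °C) then adds hydride at C2 or C4, and both flavenols ketonise to 11.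

2. Step 6. Epimerisation at C2 may be slower than reduction, facial discrimination by the catalyst may be poor, or the enolisable ketone may degrade in the basic medium. The fallback sets out from 11 and comes back at 12. L-Selectride with LiBr (THF, −78 °C), the established cis-selective reduction of flavan-3-ones, would give rac-penta-O-benzyl-epigallocatechin F4. Esterification with (S)-2-methoxy-2-phenylacetic acid (DCC, DMAP) and chromatographic separation of the diastereomers gives the (2R,3R)-configured O-methylmandelate F5. K2CO3 in MeOH–THF cleaves this ester to 12.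

3. Step 10. The electrophile may self-condense through its own C8, attack may occur at C6 positions of the dimer, or acid may scramble the existing interflavan bond. The fallback sets out from 12 and comes back at 18, and it blocks the electrophile's own nucleophilic site with a halogen cap. NBS (CH2Cl2, −78 → −40 °C) would give 8-bromo-penta-O-benzyl-epigallocatechin F6. DDQ and 2-ethoxyethanol give its 4β-(2-ethoxyethoxy) derivative F7. TMSOTf-promoted coupling with 16 gives the 8-bromo octadecabenzyl trimer F8. Hydrogenolysis over Pd(OH)2/C in the presence of Et3N removes the bromine together with all benzyl groups to give 18.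

Further compounds
F1 | step 5 | 4,6-bis(benzyloxy)-3'-[3,4,5-tris(benzyloxy)phenyl]spiro[benzofuran-2(3H),2'-oxiran]-3-one (aurone epoxide, racemic) | O=C1c2c(OCc9ccccc9)cc(OCc9ccccc9)cc2OC13OC3c1cc(OCc9ccccc9)c(OCc9ccccc9)c(OCc9ccccc9)c1
F2 | step 5 | 5,7-bis(benzyloxy)-3-hydroxy-2-[3,4,5-tris(benzyloxy)phenyl]-4H-chromen-4-one (penta-O-benzylmyricetin) | O=c1c(O)c(-c2cc(OCc9ccccc9)c(OCc9ccccc9)c(OCc9ccccc9)c2)oc2cc(OCc9ccccc9)cc(OCc9ccccc9)c12
F3 | step 5 | 5,7-bis(benzyloxy)-3-hydroxy-2-[3,4,5-tris(benzyloxy)phenyl]chromenylium chloride (penta-O-benzyldelphinidin chloride) | [Cl-].Oc1cc2c(OCc9ccccc9)cc(OCc9ccccc9)cc2[o+]c1-c1cc(OCc9ccccc9)c(OCc9ccccc9)c(OCc9ccccc9)c1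
F4 | step 6 | rac-cis-5,7-bis(benzyloxy)-2-[3,4,5-tris(benzyloxy)phenyl]chroman-3-ol (1:1 mixture of 12 and its enantiomer) | O[C@@H]1Cc2c(OCc9ccccc9)cc(OCc9ccccc9)cc2O[C@@H]1c1cc(OCc9ccccc9)c(OCc9ccccc9)c(OCc9ccccc9)c1.O[C@H]1Cc2c(OCc9ccccc9)cc(OCc9ccccc9)cc2O[C@H]1c1cc(OCc9ccccc9)c(OCc9ccccc9)c(OCc9ccccc9)c1
F5 | step 6 | (2R,3R)-5,7-bis(benzyloxy)-2-[3,4,5-tris(benzyloxy)phenyl]chroman-3-yl (S)-2-methoxy-2-phenylacetate | CO[C@@H](c1ccccc1)C(=O)O[C@@H]1Cc2c(OCc9ccccc9)cc(OCc9ccccc9)cc2O[C@@H]1c1cc(OCc9ccccc9)c(OCc9ccccc9)c(OCc9ccccc9)c1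
F6 | step 10 | (2R,3R)-5,7-bis(benzyloxy)-8-bromo-2-[3,4,5-tris(benzyloxy)phenyl]chroman-3-ol | O[C@@H]1Cc2c(OCc9ccccc9)cc(OCc9ccccc9)c(Br)c2O[C@@H]1c1cc(OCc9ccccc9)c(OCc9ccccc9)c(OCc9ccccc9)c1
F7 | step 10 | 4β-(2-ethoxyethoxy) derivative of F6 | O[C@@H]1[C@@H](OCCOCC)c2c(OCc9ccccc9)cc(OCc9ccccc9)c(Br)c2O[C@@H]1c1cc(OCc9ccccc9)c(OCc9ccccc9)c(OCc9ccccc9)c1
F8 | step 10 | 17 carrying bromine at C8 of the upper unit | O=C(O[C@@H]1[C@@H](c2c(OCc9ccccc9)cc(OCc9ccccc9)c3c2O[C@H](c2cc(OCc9ccccc9)c(OCc9ccccc9)c(OCc9ccccc9)c2)[C@H](O)C3)c2c(OCc9ccccc9)cc(OCc9ccccc9)c([C@H]3c4c(OCc9ccccc9)cc(OCc9ccccc9)c(Br)c4O[C@H](c4cc(OCc9ccccc9)c(OCc9ccccc9)c(OCc9ccccc9)c4)[C@@H]3O)c2O[C@@H]1c1cc(OCc9ccccc9)c(OCc9ccccc9)c(OCc9ccccc9)c1)c1cc(OCc9ccccc9)c(OCc9ccccc9)c(OCc9ccccc9)c1
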